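A ratio tells you where this flask stops: how the partner divides between two takers. The solid reagent dissolves to give partner. Partner turns catalyst intermediate A into target, or catalyst intermediate B into second product, and both steps run one way.

all flasks: free catalyst 1.3 mol%

| flask | starting material | second substrate | solid reagent | remark | time |
|---|---|---|---|---|---|
| Tuesday's | 0.10 M | 1 equiv | 0.90 equiv | the very flask that is asked about, followed so far |  |
| Monday's | 0.20 M | 1 equiv | 0.90 equiv | run made earlier |  |
| flask | 0.10 M | 1.00 equiv | 0.900 equiv |  | 12 h |

- Tuesday's (time / h: starting material / %, target / %): 0.833: 75.6, 23.7; 2.00: 74.0, 25.6; 2.50: 74.1, 26.1; 4.00: 73.4, 26.1
- Monday's (time / h: starting material / %, target / %): 1.00: 82.7, 17.3; 3.00: 77.8, 21.3; 5.00: 78.4, 21.1; 8.00: 78.1, 21.3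

(each reading ± 0.3 percentage points)

- why nothing more happens at 12 h, or that something still does (for what has run out or reacted, a solid counts together with what of it has only dissolved) (the partner has run out first / it is still moving / forward and back rates have come level / all of the starting material has reacted / no working catalyst is left)
- conversion of starting material at 12 h
- amount of target at 12 h, in percent of the starting material charged
- amount of target if the flask were left three thousand times as long, in percent of the starting material charged

- solid reagent is a solid; its amount is given per volume of the solution
- candidate steps: starting material + free catalyst <-> catalyst intermediate A; partner + catalyst intermediate A -> free catalyst + target; second substrate + free catalyst <-> catalyst intermediate B; partner + catalyst intermediate B -> free catalyst + second product; solid reagent <-> partner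
- at the start none of the solid reagent is in solution
- the reaction counts as stopped when no species that holds the starting material changes by six tenths of a point or more over the second half of the time

Read the last rows of the tables. Tuesday's target reads 26.1%, then 26.1%, flat within the scatter of 0.3 percentage points. Monday's also stands flat, at 21.3%. A flat end on one-way steps points to the partner supply, 0.90 equiv of solid in each run.

So take Tuesday's last row. Target took 26.1%, and I reckon second product took the remainder of the solid, 63.9%. Now define s, the selectivity factor, 0.297: the logarithm of the fraction of starting material not made into target, over the same logarithm for second substrate and second product. Monday's last row gives 0.206, less than Tuesday's. So use s at Tuesday's concentration and loading. The asked flask is Tuesday's, so I expect it to stay at its plateau.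

The forecast says the partner has run out first, with conversion 26.3%, target 26%, and 26% after the very long wait: “The likely cause is that the partner is used up.”

The flask gives the partner has run out first, conversion 26.3%, target 26.1%, and 26.1% after the very long wait.

    starting material + free catalyst ⇌ catalyst intermediate A (K = 13.0 /M, k = 67.0 /M/min)
    partner + catalyst intermediate A → free catalyst + target (k = 51.0 /M/min)
    second substrate + free catalyst ⇌ catalyst intermediate B (K = 97.0 /M, k = 36.0 /M/min)
    partner + catalyst intermediate B → free catalyst + second product (k = 180 /M/min)
    solid reagent ⇌ partner, rate k5*(cs5 - [partner]) while solid is left; crystals form when [partner] > cs5 (solubility = 0.0830 M, k = 0.0370 /min)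

The solid reagent is the limiting reagent: at 12.0 h it stands at 0%, with c(partner) at 0 M, and 74% of the starting material waits unused. In this flask at 0.292 h, catalyst intermediate A falls back 4.8 times faster than it goes on.

Now take this flask with 0.400 equiv of second substrate. Putting s into the solid balance gives 53.0% target. The simulation gives 52.8%.

(The data stem from a simulated flask with constants of no real substance; the scatter is artificial.)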